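**Plan**

- Retrosynthesis: the C3 aldehyde goes back to an ethyl ester and the 4-OH to a pivalate; ring B is then cut at C1'–C2' and C5'–C6' into a 2-ethynylbenzofuran-3-carboxylate and 1,1-dimethoxy-3-(trimethylsilyloxy)buta-1,3-diene.
- Further cuts: C2–C(sp) (iodide plus silylacetylene), the prenyl C5–CH2 bond (retro-Claisen to the O4 tertiary allyl ether), and the furan bonds O1–C2 and C3–C3a (symmetrical 2,6-dihydroxy-4-methoxybenzaldehyde plus ethyl diazoacetate).
- Forward order: ring A is bought, the furan ring is closed first, prenyl is moved from O4 to C5, the alkyne is attached at C2, ring B is built last by Diels–Alder aromatization, and the ester is then brought to the aldehyde level.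
- Enabling feature: in ring B, C1' lies ortho to the 2'-OMe and para to the 4'-OH, the pattern a 1,1-dimethoxy-3-silyloxybutadiene lays onto the internal carbon of an alkyne whose terminal carbon is electrophilic.
- Stereochemistry: ebenfuran IV has no stereocentre and no stereogenic double bond; control is regiochemical only (symmetry of the dihydroxyaldehyde for O1 versus O4, the single free ortho position for C5, polarity matching in the cycloaddition).

Key step: step 11

Remark: ring A is the benzo ring of the benzofuran, ring B the 2-aryl ring (C1'–C6'), prenyl is 3-methylbut-2-en-1-yl; compounds 1, 3, 6, 13, 16 and 17 are taken as catalogue materials.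

**Route**

Step 1
Reactants: 1 2,4,6-trimethoxybenzaldehyde
Product: 2 2,6-dihydroxy-4-methoxybenzaldehyde
Conditions: AlCl3 (4 equiv), ClCH2CH2Cl, 60 °C; then 1 M HCl
Reagents that add atoms: none
Why: Chelation-directed Lewis-acid ether cleavage, in which AlCl3 bound at the aldehyde oxygen activates only the two ortho methoxy groups for chloride attack at methyl, so the para methoxy group should remain.

Step 2
Reactants: 2 2,6-dihydroxy-4-methoxybenzaldehyde; 3 ethyl diazoacetate
Product: 5 ethyl 4-hydroxy-6-methoxy-1-benzofuran-3-carboxylate, via hemiacetal 4 (not isolated)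
Conditions: HBF4·OEt2 (10 mol%), CH2Cl2, rt; then conc. H2SO4 (cat.), rt
Reagents that add atoms: none
Why: Acid-catalysed addition of the diazo ester to the aldehyde with 1,2-aryl shift and loss of N2 gives a formyl arylacetate that one ortho phenol traps as hemiacetal 4 before dehydration to the benzofuran (salicylaldehyde–diazoacetate benzofuran annulation), and because the two phenols of 2 are equivalent the other is left as the 4-OH without a selectivity question.

Step 3
Reactants: 5 ethyl 4-hydroxy-6-methoxy-1-benzofuran-3-carboxylate; 6 tert-butyl 2-methylbut-3-en-2-yl carbonate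
Product: 7 ethyl 6-methoxy-4-[(2-methylbut-3-en-2-yl)oxy]-1-benzofuran-3-carboxylate
Conditions: Pd(PPh3)4 (5 mol%), THF, 4 Å MS, 0 °C to rt
Reagents that add atoms: none
Why: Tsuji–Trost O-allylation, in which ionisation of 6 by zerovalent palladium gives a 1,1-dimethylallyl complex plus tert-butoxide and the phenoxide attacks the more substituted allyl terminus under kinetic control to give the tertiary ether.

Step 4
Reactants: 7 ethyl 6-methoxy-4-[(2-methylbut-3-en-2-yl)oxy]-1-benzofuran-3-carboxylate
Product: 9 ethyl 4-hydroxy-6-methoxy-5-(3-methylbut-2-en-1-yl)-1-benzofuran-3-carboxylate, via ortho-dienone 8 (not isolated)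
Conditions: PhMe, 110 °C (sealed tube)
Reagents that add atoms: none
Why: Aromatic Claisen rearrangement, whose (3,3) shift can only reach C5 because the other ortho position (C3a) is the ring fusion, turns the 1,1-dimethylallyl ether into the linear prenyl group, and dienone 8 enolises to the phenol.

Step 5
Reactants: 9 ethyl 4-hydroxy-6-methoxy-5-(3-methylbut-2-en-1-yl)-1-benzofuran-3-carboxylate
Product: 10 ethyl 4-(2,2-dimethylpropanoyloxy)-6-methoxy-5-(3-methylbut-2-en-1-yl)-1-benzofuran-3-carboxylate
Conditions: PivCl, Et3N, DMAP (cat.), CH2Cl2, 0 °C to rt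
Reagents that add atoms: pivaloyl chloride, CC(C)(C)C(=O)Cl
Why: DMAP-catalysed O-acylation gives a pivalate that has no enolisable hydrogen, tolerates amide bases and Pd/Cu coupling, makes ring A a weaker donor for the cycloaddition and is removed later by the hydride that reduces the ester.

Step 6
Reactants: 10 ethyl 4-(2,2-dimethylpropanoyloxy)-6-methoxy-5-(3-methylbut-2-en-1-yl)-1-benzofuran-3-carboxylate
Product: 12 ethyl 4-(2,2-dimethylpropanoyloxy)-2-iodo-6-methoxy-5-(3-methylbut-2-en-1-yl)-1-benzofuran-3-carboxylate, via 2-magnesiated benzofuran 11 (not isolated)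
Conditions: TMPMgCl·LiCl (1.3 equiv), THF, −30 °C; then I2, −30 °C to rt
Reagents that add atoms: iodine, II
Why: Directed deprotonative magnesiation takes C2–H, the most acidic position (flanked by the ring oxygen and the C3 ester), with a hindered amide base that spares both esters, and iodinolysis of the C–Mg bond gives the 2-iodide.

Step 7
Reactants: 12 ethyl 4-(2,2-dimethylpropanoyloxy)-2-iodo-6-methoxy-5-(3-methylbut-2-en-1-yl)-1-benzofuran-3-carboxylate; 13 ethynyltrimethylsilane
Product: 15 ethyl 4-(2,2-dimethylpropanoyloxy)-2-ethynyl-6-methoxy-5-(3-methylbut-2-en-1-yl)-1-benzofuran-3-carboxylate, via silylalkyne 14 (not isolated)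
Conditions: PdCl2(PPh3)2 (3 mol%), CuI (5 mol%), Et3N, THF, rt, argon; then K2CO3 (cat.), EtOH, 0 °C
Reagents that add atoms: none
Why: Sonogashira coupling of the electron-poor heteroaryl iodide followed by base-catalysed ethanolysis of the C–Si bond, with ethanol chosen to match the ethyl ester and the hindered pivalate expected to survive the brief, cold treatment.

Step 8
Reactants: 16 acetyl chloride; 17 1,1-dichloroethene
Product: 19 4,4-dichlorobut-3-en-2-one, via 4,4,4-trichlorobutan-2-one 18 (not isolated)
Conditions: AlCl3 (1.1 equiv), CH2Cl2, 0 °C to rt; ice water; steam distillation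
Reagents that add atoms: none
Why: Friedel–Crafts-type acylation of the alkene (acylium addition, chloride capture) followed by loss of HCl on distillation gives the conjugated β,β-dichloroenone.

Step 9
Reactants: 19 4,4-dichlorobut-3-en-2-one
Product: 20 4,4-dimethoxybut-3-en-2-one
Conditions: NaOMe (2.1 equiv), MeOH, 0 °C to rt
Reagents that add atoms: sodium methoxide, C[O-].[Na+]
Why: Twofold addition–elimination (vinylic substitution) of methoxide at the β-carbon of the enone replaces both chlorides and gives the ketene acetal.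

Step 10
Reactants: 20 4,4-dimethoxybut-3-en-2-one
Product: 21 1,1-dimethoxy-3-(trimethylsilyloxy)buta-1,3-diene
Conditions: Me3SiCl, Et3N, ZnCl2 (cat.), PhMe, 40 °C
Reagents that add atoms: chlorotrimethylsilane, C[Si](C)(C)Cl
Why: Soft enolisation of the methyl ketone and O-silylation (silyl enol ether formation, as used for 1-alkoxy-3-silyloxybutadienes) gives the cross-conjugated diene, to be distilled and used fresh.

Step 11
Reactants: 15 ethyl 4-(2,2-dimethylpropanoyloxy)-2-ethynyl-6-methoxy-5-(3-methylbut-2-en-1-yl)-1-benzofuran-3-carboxylate; 21 1,1-dimethoxy-3-(trimethylsilyloxy)buta-1,3-diene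
Product: 24 ethyl 4-(2,2-dimethylpropanoyloxy)-2-(4-hydroxy-2-methoxyphenyl)-6-methoxy-5-(3-methylbut-2-en-1-yl)-1-benzofuran-3-carboxylate, via cycloadduct 22 (not isolated), via aryl silyl ether 23 (not isolated)
Conditions: 21 (3 equiv), PhMe, 110 °C (sealed tube); then 1 M HCl, THF, 0 °C
Reagents that add atoms: none
Why: Proposed new method: the terminal alkyne carbon of 15 is the δ-position of the alkyne–C2=C3–ester acceptor, so the CH2 terminus of 21, made nucleophilic by three oxygen donors, should bond there (C5'–C6') while the ketene-acetal carbon bonds to the internal alkyne carbon (C1'–C2') in a concerted but strongly asynchronous (4+2) cycloaddition that closes ring B as a six-membered carbocycle from an open-chain diene. The closest known reaction type is the Diels–Alder aromatization of 1,1-dialkoxy-3-silyloxybutadienes with propiolates and ynones, which gives 2-alkoxy-4-hydroxyaryl carbonyl compounds with this orientation; here the activation is only vinylogous, which is why heat, excess diene and an acyloxy instead of an alkoxy group at O4 (less donation into C3a–C3) are used. 1,4-Cyclohexadiene 22 should lose methanol to give aryl silyl ether 23, and dilute acid frees the 4'-phenol of 24. No stereocentre is formed. The step needs regioselectivity, secured by matching the nucleophilic diene terminus with the alkyne carbon polarised by the C3 ester, and chemoselectivity, secured by the steric shielding and aromaticity of the tetrasubstituted C2=C3 bond and by carrying an ester at C3, since an aldehyde would react with the diene at the carbonyl group.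

Step 12
Reactants: 24 ethyl 4-(2,2-dimethylpropanoyloxy)-2-(4-hydroxy-2-methoxyphenyl)-6-methoxy-5-(3-methylbut-2-en-1-yl)-1-benzofuran-3-carboxylate
Product: 25 3-(hydroxymethyl)-2-(4-hydroxy-2-methoxyphenyl)-6-methoxy-5-(3-methylbut-2-en-1-yl)-1-benzofuran-4-ol
Conditions: i-Bu2AlH (6 equiv), CH2Cl2, −78 to 0 °C; aq. potassium sodium tartrate
Reagents that add atoms: none
Why: Hydride reduction with excess i-Bu2AlH should take the ethyl ester to the primary alcohol and cleave the aryl pivalate in the same flask, and the neutral tartrate work-up protects the ionisation-prone benzylic carbinol.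

Step 13
Reactants: 25 3-(hydroxymethyl)-2-(4-hydroxy-2-methoxyphenyl)-6-methoxy-5-(3-methylbut-2-en-1-yl)-1-benzofuran-4-ol
Product: 26 4-hydroxy-2-(4-hydroxy-2-methoxyphenyl)-6-methoxy-5-(3-methylbut-2-en-1-yl)-1-benzofuran-3-carbaldehyde (ebenfuran IV)
Conditions: MnO2 (activated, 15 equiv), CH2Cl2, rt
Reagents that add atoms: none
Why: MnO2 oxidation of an activated heteroaryl (benzylic-type) alcohol should stop at the aldehyde and leave the phenols and the prenyl alkene untouched.

**Compound list**

1 | 2,4,6-trimethoxybenzaldehyde | COc1cc(OC)c(C=O)c(OC)c1 | starting material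
2 | 2,6-dihydroxy-4-methoxybenzaldehyde | COc1cc(O)c(C=O)c(O)c1 | intermediate
3 | ethyl diazoacetate | CCOC(=O)C=[N+]=[N-] | starting material
4 | ethyl 2,4-dihydroxy-6-methoxy-2,3-dihydro-1-benzofuran-3-carboxylate (hemiacetal, diastereomer mixture) | CCOC(=O)C1C(O)Oc2cc(OC)cc(O)c12 | intermediate (not isolated)
5 | ethyl 4-hydroxy-6-methoxy-1-benzofuran-3-carboxylate | CCOC(=O)c1coc2cc(OC)cc(O)c12 | intermediate
6 | tert-butyl 2-methylbut-3-en-2-yl carbonate | CC(C)(C)OC(=O)OC(C)(C)C=C | starting material
7 | ethyl 6-methoxy-4-[(2-methylbut-3-en-2-yl)oxy]-1-benzofuran-3-carboxylate | CCOC(=O)c1coc2cc(OC)cc(OC(C)(C)C=C)c12 | intermediate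
8 | ethyl 6-methoxy-5-(3-methylbut-2-en-1-yl)-4-oxo-4,5-dihydro-1-benzofuran-3-carboxylate (ortho-dienone, racemic) | CCOC(=O)C1=COC2=C1C(=O)C(CC=C(C)C)C(OC)=C2 | intermediate (not isolated)
9 | ethyl 4-hydroxy-6-methoxy-5-(3-methylbut-2-en-1-yl)-1-benzofuran-3-carboxylate | CCOC(=O)c1coc2cc(OC)c(CC=C(C)C)c(O)c12 | intermediate
10 | ethyl 4-(2,2-dimethylpropanoyloxy)-6-methoxy-5-(3-methylbut-2-en-1-yl)-1-benzofuran-3-carboxylate | CCOC(=O)c1coc2cc(OC)c(CC=C(C)C)c(OC(=O)C(C)(C)C)c12 | intermediate
11 | ethyl 2-(chloromagnesio)-4-(2,2-dimethylpropanoyloxy)-6-methoxy-5-(3-methylbut-2-en-1-yl)-1-benzofuran-3-carboxylate | CCOC(=O)c1c([Mg]Cl)oc2cc(OC)c(CC=C(C)C)c(OC(=O)C(C)(C)C)c12 | intermediate (not isolated)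
12 | ethyl 4-(2,2-dimethylpropanoyloxy)-2-iodo-6-methoxy-5-(3-methylbut-2-en-1-yl)-1-benzofuran-3-carboxylate | CCOC(=O)c1c(I)oc2cc(OC)c(CC=C(C)C)c(OC(=O)C(C)(C)C)c12 | intermediate
13 | ethynyltrimethylsilane | C#C[Si](C)(C)C | starting material
14 | ethyl 4-(2,2-dimethylpropanoyloxy)-6-methoxy-5-(3-methylbut-2-en-1-yl)-2-[(trimethylsilyl)ethynyl]-1-benzofuran-3-carboxylate | CCOC(=O)c1c(C#C[Si](C)(C)C)oc2cc(OC)c(CC=C(C)C)c(OC(=O)C(C)(C)C)c12 | intermediate (not isolated)
15 | ethyl 4-(2,2-dimethylpropanoyloxy)-2-ethynyl-6-methoxy-5-(3-methylbut-2-en-1-yl)-1-benzofuran-3-carboxylate | CCOC(=O)c1c(C#C)oc2cc(OC)c(CC=C(C)C)c(OC(=O)C(C)(C)C)c12 | intermediate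
16 | acetyl chloride | CC(=O)Cl | starting material
17 | 1,1-dichloroethene | C=C(Cl)Cl | starting material
18 | 4,4,4-trichlorobutan-2-one | CC(=O)CC(Cl)(Cl)Cl | intermediate (not isolated)
19 | 4,4-dichlorobut-3-en-2-one | CC(=O)C=C(Cl)Cl | intermediate
20 | 4,4-dimethoxybut-3-en-2-one | CC(=O)C=C(OC)OC | intermediate
21 | 1,1-dimethoxy-3-(trimethylsilyloxy)buta-1,3-diene | COC(OC)=CC(=C)O[Si](C)(C)C | intermediate
22 | ethyl 2-[6,6-dimethoxy-4-(trimethylsilyloxy)cyclohexa-1,4-dien-1-yl]-4-(2,2-dimethylpropanoyloxy)-6-methoxy-5-(3-methylbut-2-en-1-yl)-1-benzofuran-3-carboxylate | CCOC(=O)c1c(C3=CCC(O[Si](C)(C)C)=CC3(OC)OC)oc2cc(OC)c(CC=C(C)C)c(OC(=O)C(C)(C)C)c12 | intermediate (not isolated)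
23 | ethyl 4-(2,2-dimethylpropanoyloxy)-6-methoxy-2-[2-methoxy-4-(trimethylsilyloxy)phenyl]-5-(3-methylbut-2-en-1-yl)-1-benzofuran-3-carboxylate | CCOC(=O)c1c(-c3ccc(O[Si](C)(C)C)cc3OC)oc2cc(OC)c(CC=C(C)C)c(OC(=O)C(C)(C)C)c12 | intermediate (not isolated)
24 | ethyl 4-(2,2-dimethylpropanoyloxy)-2-(4-hydroxy-2-methoxyphenyl)-6-methoxy-5-(3-methylbut-2-en-1-yl)-1-benzofuran-3-carboxylate | CCOC(=O)c1c(-c3ccc(O)cc3OC)oc2cc(OC)c(CC=C(C)C)c(OC(=O)C(C)(C)C)c12 | intermediate
25 | 3-(hydroxymethyl)-2-(4-hydroxy-2-methoxyphenyl)-6-methoxy-5-(3-methylbut-2-en-1-yl)-1-benzofuran-4-ol | OCc1c(-c3ccc(O)cc3OC)oc2cc(OC)c(CC=C(C)C)c(O)c12 | intermediate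
26 | ebenfuran IV, 4-hydroxy-2-(4-hydroxy-2-methoxyphenyl)-6-methoxy-5-(3-methylbut-2-en-1-yl)-1-benzofuran-3-carbaldehyde | COc1cc(O)ccc1-c1oc2cc(OC)c(CC=C(C)C)c(O)c2c1C=O | target

**Count and risks**

Total step count: 13 (steps 1–7 and 11–13 on the main line, steps 8–10 for the diene).
Longest linear sequence: 10 steps, from 1 to 26 (steps 1–7, 11, 12, 13).

Step 11 (the new cycloaddition). The alkyne is activated only through C2=C3 and the ester, so the cycloaddition may be slower than the thermal and protic decay of the diene and the alkyne would then be recovered; addition of the diene across C2=C3 is the other conceivable leak. The fallback brings ring B in ready-made by known chemistry and leaves the route at 12. Bought 4-bromo-3-methoxyphenol (COc1cc(O)ccc1Br) would be borylated (B2pin2, PdCl2(dppf), KOAc, dioxane, 90 °C) to 3-methoxy-4-(4,4,5,5-tetramethyl-1,3,2-dioxaborolan-2-yl)phenol F1. Suzuki–Miyaura coupling of F1 with iodide 12 (PdCl2(dppf), K3PO4, dioxane–water, 80 °C) should then give 24, where the route is rejoined.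

Step 2. The annulation is established for salicylaldehydes with one phenol; with two, the acid-activated diazo ester may alkylate the spare phenol, or addition to an aldehyde that is hydrogen-bonded from both sides may stall. The fallback sets out from 2 and returns at 5. Benzyl bromide (1 equiv, K2CO3, acetone) should give 2-(benzyloxy)-6-hydroxy-4-methoxybenzaldehyde F2, because the remaining phenol is chelated. The same diazoacetate annulation would then run on a normal mono-phenol through ethyl 4-(benzyloxy)-2-hydroxy-6-methoxy-2,3-dihydro-1-benzofuran-3-carboxylate F3 to ethyl 4-(benzyloxy)-6-methoxy-1-benzofuran-3-carboxylate F4. Hydrogenolysis (H2, Pd/C, EtOAc) frees the 4-OH and gives 5.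

Step 3. The phenoxide is hindered and hydrogen-bonded to the ester, so it may attack the unsubstituted allyl terminus, or palladium may equilibrate the tertiary ether to the linear prenyl ether; either would put a 1,1-dimethylallyl group on C5 after rearrangement. The fallback sets out from 5 and returns at 7. Copper-catalysed propargylation (3-chloro-3-methylbut-1-yne, DBU, CuCl2 cat., MeCN, 0 °C) can only give the tertiary ether ethyl 6-methoxy-4-[(2-methylbut-3-yn-2-yl)oxy]-1-benzofuran-3-carboxylate F5. Semihydrogenation (H2, Pd/CaCO3 poisoned with Pb(OAc)2, quinoline, EtOAc) then gives 7.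

**Further compounds**

F1 | step 11 | 3-methoxy-4-(4,4,5,5-tetramethyl-1,3,2-dioxaborolan-2-yl)phenol | COc1cc(O)ccc1B1OC(C)(C)C(C)(C)O1
F2 | step 2 | 2-(benzyloxy)-6-hydroxy-4-methoxybenzaldehyde | COc1cc(O)c(C=O)c(OCc2ccccc2)c1
F3 | step 2 | ethyl 4-(benzyloxy)-2-hydroxy-6-methoxy-2,3-dihydro-1-benzofuran-3-carboxylate | CCOC(=O)C1C(O)Oc2cc(OC)cc(OCc3ccccc3)c12
F4 | step 2 | ethyl 4-(benzyloxy)-6-methoxy-1-benzofuran-3-carboxylate | CCOC(=O)c1coc2cc(OC)cc(OCc3ccccc3)c12
F5 | step 3 | ethyl 6-methoxy-4-[(2-methylbut-3-yn-2-yl)oxy]-1-benzofuran-3-carboxylate | CCOC(=O)c1coc2cc(OC)cc(OC(C)(C)C#C)c12
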